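The constants are those of an exercise; the result is computed.

**Leftover solid.** The flask holds more solid substrate than reagent, and at most 70.0% of that solid can become target, so a leftover of solid stays and feeds the solution.

solid substrate 10 mM; reagent 7.00 mM; time 1.0 min

    solid substrate ⇌ dissolved substrate, rate k1*(cs1 - [dissolved substrate]) while solid is left; crystals form when [dissolved substrate] > cs1 (cs1 = 0.30 mM, k1 = 0.11 s⁻¹)
    dissolved substrate + reagent ⇌ target (K2 = 4600 M⁻¹, k2 = 5.5 M⁻¹ s⁻¹)
    reagent → side product (k3 = 0.0022 s⁻¹)
    solid product ⇌ target, rate k4*(cs4 - [target]) while solid is left; crystals form when [target] > cs4 (cs4 = 3.4 mM, k4 = 0.51 s⁻¹)

- amounts and yields of target count solid product too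
- given per volume of solution although it is solid: solid substrate, solid product
- at the start none of the solid substrate is in solution
- dissolved substrate means what is dissolved; the solid is not counted in it
- run time (flask): 1.0 min

- the target and solid product together standing at 1.0 min, as a percentage of the solid substrate charged
- concentration of dissolved substrate in solution at 1.0 min, in percent of saturation

**One number.** Dissolved substrate is fed in proportion to its gap below saturation. Reagent removes it in a pseudo-first-order way. Equating the two puts its level at saturation divided by one plus D. Here D, the consumption number (a Damköhler number), is the forward rate constant of the reagent step times the reagent concentration, over the dissolution coefficient. At the charge, D is 0.350, which gives 0.222 mM.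

**Second round.** That level makes 0.513 mM of target in 1.0 min. Reagent pays for this and also feeds side product, with a half-life of 5.3 min. My mean reagent is therefore 6.31 mM, and D becomes 0.316. The solution fills with a lag of 6.91 s, shorter than the run. My reckoning then gives 4.20% of target. Reagent ends near 5.71 mM, which gives 77.8% of saturation. So one number was not enough: D at the charge gave 5.13% of the solid substrate charged, more than the 4.20% reckoned with falling reagent and the lag. Target stays below its solubility, so no crystals are expected.

**Forecast.** The forecast gives 4.1% and 79%, with the level below saturation because “the reagent keeps consuming it”. My own figures are 4.20% and 77.8%.

**Result.** The simulation gives 4.08% and 78.2%. The flask's reagent reading of 82.1% of its charge makes D 0.288, hence 77.7% of saturation. The neighbouring flask, with 12 mM of reagent and the same solid substrate and time, starts at D = 0.600. The same two rounds give mean reagent 10.9 mM and 6.29% of target. Its reagent reading of 82.8% of its charge gives 66.8% of saturation. That neighbouring flask gave 6.12%, with dissolved substrate at 67.7% of saturation.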